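The plan rests on breaking the C9–C10 bond of ring B, which turns ring A into a flat phenol. It uses two features of the target. Quaternary C10 stands para to oxygen-bearing C3 in ring A, and C9 sits beside the C8=C17 exocyclic methylene, the signature of an allylsilane that has reacted at its far end. One oxidation with a chiral trivalent-iodine reagent dearomatises ring A, joins C9 to C10, closes ring B, sets both stereocentres and expels silicon to leave the methylene. The precursor is a 2,4-dimethylphenol whose C5 carries a two-carbon tether to a (Z)-trisubstituted allyltrimethylsilane ending in a 3-furylethyl arm. The furan later becomes the (Z)-enediol.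

Key step: step 11

**Remarks on the chemistry**

- **Numbering:** labdane numbers are used. Ring A is C1–C5 plus C10 and ring B is C5–C10. C17 is the methylene carbon on C8, C18 the CH2OH on C4, C19 the CH3 on C4, C20 the CH3 on C10, C11/C12 the side-chain CH2 groups, and C13–C16 the furan or enediol carbons. The target is (2S,3S,4S,5S,9R,10S,13Z) in the ent-labdane series: a trans-decalin with C20 and C19 axial, and C18, O2, O3 and C11 equatorial.
- **Choice of antipode:** the sense of induction of the chiral iodane cannot be predicted. Either antipode can be made from the corresponding lactate, and a test run would show which one favours the required face of C10.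
- **Iodane reagent:** it is the C2-symmetric Ar*I(OAc)2, CC(=O)OI(OC(C)=O)c1c(OC(C)C(=O)Nc2c(C)cc(C)cc2C)cccc1OC(C)C(=O)Nc1c(C)cc(C)cc1C. It is preformed from the commercial iodoarene (Selectfluor, AcOH/MeCN) and used stoichiometrically, so no peracid meets the furan or the allylsilane.
- **Structure check:** the (Z)-alkene of the phenol (CH2SiMe3 cis to C11) leads to H9 anti to C20, and the (9R,10S) dienone has the configuration of the target. No structure needed correction.
- **Design choices:**
  - The alkyne is C-silylated during the first coupling.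
  - The alkene geometry is locked in an isolable (Z)-alkenyl iodide.
  - O2 is silylated before C3 is reduced, so that O3 is the only free hydroxyl at the angeloylation.
  - The silyl ethers stay on until the last step, so that no free hydroxyl sits next to the angelate in a hydride medium.

**Route**

Step 1
Reactants: 1 2-bromo-1,3-dimethylbenzene
Product: 2 1-(3-bromo-2,4-dimethylphenyl)ethan-1-one
Conditions: AcCl, AlCl3, CH2Cl2, 0 °C
Reagents that add atoms: acetyl chloride, CC(=O)Cl
Why: Friedel–Crafts acylation should go to the only ring position that is ortho to one methyl and para to the other, since the site para to bromine is meta to both activating groups.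

Step 2
Reactants: 2 1-(3-bromo-2,4-dimethylphenyl)ethan-1-one
Product: 3 3-bromo-2,4-dimethylphenyl acetate
Conditions: mCPBA, CF3CO2H (cat.), CH2Cl2, 25 °C
Reagents that add atoms: mCPBA, O=C(OO)c1cccc(Cl)c1
Why: In the Baeyer–Villiger oxidation of this electron-rich, ortho-twisted acetophenone the aryl group migrates in preference to methyl, which places the future O3 next to the methyl-bearing C4.

Step 3
Reactants: 3 3-bromo-2,4-dimethylphenyl acetate; 4 (4-bromobut-1-yn-1-yl)trimethylsilane
Product: 6 2,4-dimethyl-3-[4-(trimethylsilyl)but-3-yn-1-yl]phenyl acetate, via butynylzinc bromide 5 (not isolated)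
Conditions: 4, Zn dust, LiCl, THF, 50 °C; then 3, Pd(OAc)2 (2 mol %), SPhos (4 mol %), THF, 50 °C
Reagents that add atoms: none
Why: Negishi sp3–sp2 coupling with a bulky biarylphosphine tolerates the two ortho methyl groups and the acetate, and silicon on the alkyne removes the acidic C–H that could quench the alkylzinc reagent.

Step 4
Reactants: 6 2,4-dimethyl-3-[4-(trimethylsilyl)but-3-yn-1-yl]phenyl acetate
Product: 7 3-(but-3-yn-1-yl)-2,4-dimethylphenol
Conditions: K2CO3 (0.3 equiv), MeOH, 25 °C
Reagents that add atoms: none
Why: Base-catalysed methanolysis cleaves the aryl acetate by transesterification and the alkynyl C–Si bond by protodesilylation in the same pot.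

Step 5
Reactants: 7 3-(but-3-yn-1-yl)-2,4-dimethylphenol
Product: 8 [3-(but-3-yn-1-yl)-2,4-dimethylphenoxy](tert-butyl)dimethylsilane
Conditions: TBSCl, imidazole, DMF, 25 °C
Reagents that add atoms: TBSCl, CC(C)(C)[Si](C)(C)Cl
Why: Standard O-silylation masks the acidic phenol, which would otherwise consume the organocopper reagent and be ring-iodinated in the next step.

Step 6
Reactants: 8 [3-(but-3-yn-1-yl)-2,4-dimethylphenoxy](tert-butyl)dimethylsilane
Product: 10 tert-butyl{3-[(3Z)-4-iodo-3-[(trimethylsilyl)methyl]but-3-en-1-yl]-2,4-dimethylphenoxy}dimethylsilane, via alkenylcopper 9 (not isolated)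
Conditions: Me3SiCH2MgCl, CuBr·SMe2, Et2O, −30 °C; 8, −30 → 10 °C; then I2, THF, −60 → 0 °C
Reagents that add atoms: (trimethylsilyl)methylmagnesium chloride, C[Si](C)(C)C[Mg]Cl; iodine, II
Why: Carbocupration of a terminal alkyne is a syn addition that puts the silylmethyl group on internal C8 and copper on C9, and iodinolysis with retention leaves CH2SiMe3 and iodine cis, the (Z)-geometry on which the C9/C10 relationship later depends.

Step 7
Reactants: 11 3-bromofuran
Product: 13 2-(furan-3-yl)ethan-1-ol, via 3-lithiofuran 12 (not isolated)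
Conditions: n-BuLi, THF, −78 °C; ethylene oxide, BF3·OEt2, −78 °C; aq. NaHCO3
Reagents that add atoms: ethylene oxide, C1CO1
Why: Bromine–lithium exchange kept at −78 °C, cold enough to prevent drift to the 2-lithio isomer, followed by BF3-assisted epoxide opening is the usual two-carbon homologation of 3-bromofuran.

Step 8
Reactants: 13 2-(furan-3-yl)ethan-1-ol
Product: 14 3-(2-iodoethyl)furan
Conditions: I2, PPh3, imidazole, CH2Cl2, 0 °C
Reagents that add atoms: iodine, II
Why: Appel-type iodination of a primary alcohol runs under essentially neutral conditions that the acid-sensitive furan tolerates.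

Step 9
Reactants: 10 (Z)-alkenyl iodide; 14 3-(2-iodoethyl)furan
Product: 16 tert-butyl{3-[(3Z)-6-(furan-3-yl)-3-[(trimethylsilyl)methyl]hex-3-en-1-yl]-2,4-dimethylphenoxy}dimethylsilane, via furylethylzinc iodide 15 (not isolated)
Conditions: 14, Zn dust, LiCl, THF, 25 °C; then 10, Pd(dppf)Cl2 (3 mol %), THF, 25 → 40 °C
Reagents that add atoms: none
Why: Negishi coupling of a primary alkylzinc iodide with an alkenyl iodide goes with retention of alkene geometry and leaves the allylsilane, furan and aryl silyl ether untouched, which makes it safer than direct alkylation of an alkenylcopper species.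

Step 10
Reactants: 16 silyl-protected cyclisation precursor
Product: 17 3-[(3Z)-6-(furan-3-yl)-3-[(trimethylsilyl)methyl]hex-3-en-1-yl]-2,4-dimethylphenol
Conditions: Cs2CO3 (0.5 equiv), DMF/H2O 10:1, 25 °C
Reagents that add atoms: none
Why: Aryl silyl ethers are hydrolysed by mild carbonate base because phenoxide is a good leaving group, so no fluoride or acid that could protodesilylate the allylsilane is needed.

Step 11
Reactants: 17 3-[(3Z)-6-(furan-3-yl)-3-[(trimethylsilyl)methyl]hex-3-en-1-yl]-2,4-dimethylphenol
Product: 19 (4aS,5R)-5-[2-(furan-3-yl)ethyl]-1,4a-dimethyl-6-methylidene-5,6,7,8-tetrahydronaphthalen-2(4aH)-one, via aryloxyiodane 18 (not isolated)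
Conditions: Ar*I(OAc)2 (1.1 equiv of whichever enantiomer delivers the (4aS,5R) product, preformed, slow addition), CH2Cl2/(CF3)2CHOH 9:1, 0.005 M, −40 °C
Reagents that add atoms: none
Why: Proposed new method: the phenol displaces one acetate on trivalent iodine to give aryloxyiodane 18, whose O–I bond breaks with loss of the aryl iodide while C9, the γ-carbon of the allylsilane, bonds to the para carbon C10 from one face of ring A, and the β-silyl cation at C8 then hands Me3Si to acetate, so the new alkene can only be C8=C17. The closest known reaction types are the racemic iodane-mediated para-dearomatisation of 4-alkylphenols by allylsilanes and other carbon nucleophiles and the enantioselective lactate-iodane dearomatisations, which so far give high selectivity only with oxygen nucleophiles, so the new element is asking such a reagent to choose the face for a C–C bond. Ring B closes in a 6-endo-trig mode with respect to the C8=C9 π bond (an intramolecular SE2′ reaction) with C6 and C7 as the tether. C10 is set by the chiral iodane, which must stay bound to O3 during bond formation (low temperature, mostly CH2Cl2, little fluoroalcohol) so that its lactamide arms screen one face, whereas C9 is set relative to C10 by the (Z)-alkene, because the two-atom tether lets C8 lie only outside ring A, which puts H9 over the ring and C11 (cis to CH2SiMe3) outside it and so makes H9 anti to C20. The step needs attack at para C10 and not at ortho C4, both of which would close a six-membered ring from C5, and this should follow from the larger LUMO coefficient at the para carbon, the bulky iodanyl group beside C4 and the greater stability of the cross-conjugated dienone. It also needs the allylsilane to outrun the furan, which intramolecularity (the furan could only close a ten-membered ring) and high dilution should secure.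

Step 12
Reactants: 19 cross-conjugated dienone
Product: 21 (4aS,5R)-5-[2-(furan-3-yl)ethyl]-1,4a-dimethyl-6-methylidene-4,4a,5,6,7,8-hexahydronaphthalen-2(3H)-one, via copper dienolate 20 (not isolated)
Conditions: [(Ph3P)CuH]6 (0.25 equiv), H2O (5 equiv), degassed toluene, 25 °C
Reagents that add atoms: none
Why: Copper hydride conjugate reduction delivers hydride only to the disubstituted C1=C2 enone arm, since the tetrasubstituted C4=C5 arm, the isolated C8=C17 alkene and the furan are inert to this soft hydride.

Step 13
Reactants: 21 C4=C5 enone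
Product: 23 (1S,4aS,5R,8aS)-5-[2-(furan-3-yl)ethyl]-1-(hydroxymethyl)-1,4a-dimethyl-6-methylideneoctahydronaphthalen-2(1H)-one, via lithium enolate 22 (not isolated)
Conditions: Li, NH3(l)/THF, t-BuOH (1 equiv), −78 → −33 °C; isoprene until colourless; evaporate NH3; CH2O (gas, from cracked paraformaldehyde), THF, −78 → −30 °C; aq. NH4Cl
Reagents that add atoms: formaldehyde, C=O
Why: Dissolving-metal enone reduction protonates C5 axially to give the trans ring fusion (H5 anti to C20) and releases the C3–C4 enolate regiospecifically, and this enolate undergoes aldol addition to formaldehyde on the face away from axial C20, so that C18 ends up equatorial and C19 axial.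

Step 14
Reactants: 23 keto alcohol
Product: 24 C18 tert-butyldimethylsilyl ether of 23 (4S,5S,9R,10S)
Conditions: TBSCl, imidazole, DMF, 25 °C
Reagents that add atoms: TBSCl, CC(C)(C)[Si](C)(C)Cl
Why: Silylation of the primary neopentyl alcohol blocks retro-aldol loss of formaldehyde under the strong base of the next step.

Step 15
Reactants: 24 silyloxy ketone
Product: 26 (2S)-2-hydroxy derivative of 24 (equatorial OH at C2, C3 ketone), via potassium enolate 25 (not isolated)
Conditions: KN(SiMe3)2, THF, −78 °C; 3-phenyl-2-(phenylsulfonyl)oxaziridine, −78 °C; AcOH quench at −78 °C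
Reagents that add atoms: 3-phenyl-2-(phenylsulfonyl)oxaziridine, O=S(=O)(N1OC1c1ccccc1)c1ccccc1
Why: With C4 quaternary only the C2 enolate can form, and its hydroxylation by the N-sulfonyloxaziridine (Davis oxidation) should take place on the face opposite the axial methyl groups C19 and C20 to give the equatorial (2S)-alcohol, which is also the more stable epimer.

Step 16
Reactants: 26 2-hydroxy ketone
Product: 27 O2 triethylsilyl ether of 26
Conditions: TESCl, imidazole, DMAP (cat.), CH2Cl2, 0 → 25 °C
Reagents that add atoms: TESCl, CC[Si](Cl)(CC)CC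
Why: Silylating O2 before C3 is reduced makes the later acylation unambiguous, because in a free 2,3-diol the less hindered O2 would be acylated first.

Step 17
Reactants: 27 2-silyloxy ketone
Product: 28 (2S,3S)-3-alcohol (O3 equatorial and trans to O2; O2 as TES ether, O18 as TBS ether)
Conditions: NaBH4, MeOH/THF, −20 → 0 °C
Reagents that add atoms: none
Why: Borohydride reduction follows the axial trajectory on the face free of the axial C19 and C20 methyl groups, the normal course for 4,4-disubstituted 3-ketones of this ring system, and gives the equatorial (3S)-alcohol.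

Step 18
Reactants: 28 C3 alcohol; 29 angelic acid, (Z)-2-methylbut-2-enoic acid
Product: 31 3-O-angelate of 28, via mixed anhydride 30 (not isolated)
Conditions: 29, 2,4,6-trichlorobenzoyl chloride, Et3N, toluene, 25 °C; then 28, toluene, 80 °C
Reagents that add atoms: none
Why: Mixed-anhydride (Yamaguchi-type) esterification run without a nucleophilic catalyst acylates hindered secondary alcohols at the less hindered angeloyl carbonyl and avoids the addition–elimination pathway that turns angelates into tiglates.

Step 19
Reactants: 31 furan angelate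
Product: 34 (13Z)-15,16-diol (angelate on O3, TES on O2, TBS on O18), via furan endoperoxide 32 (not isolated), via cis-enedial 33 (not isolated)
Conditions: O2, hν (visible), tetraphenylporphyrin (cat.), CH2Cl2, −78 °C; Me2S, −78 → −20 °C; then MeOH, CeCl3·7H2O, NaBH4, −78 → 0 °C
Reagents that add atoms: oxygen, O=O
Why: Singlet oxygen adds [4+2] to the electron-rich furan far faster than it undergoes the ene reaction with the 1,1-disubstituted or the ester-conjugated alkene, sulfide reduction opens the endoperoxide to the cis-enedial, and Luche 1,2-reduction keeps the ring-derived (Z)-geometry.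

Step 20
Reactants: 34 bis-silylated diol
Product: 35 target CNP0324138.1
Conditions: HF·pyridine, pyridine, THF, 0 → 25 °C
Reagents that add atoms: none
Why: Buffered HF·pyridine desilylation removes both silyl ethers in a weakly acidic medium in which the angelate should neither migrate to O2 or O18 nor isomerise, and in which the exocyclic alkene and the allylic diol are left alone.

**Compound list**

1 | 2-bromo-1,3-dimethylbenzene | Cc1cccc(C)c1Br | starting material
2 | 1-(3-bromo-2,4-dimethylphenyl)ethan-1-one | CC(=O)c1ccc(C)c(Br)c1C | intermediate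
3 | 3-bromo-2,4-dimethylphenyl acetate | CC(=O)Oc1ccc(C)c(Br)c1C | intermediate
4 | (4-bromobut-1-yn-1-yl)trimethylsilane | C[Si](C)(C)C#CCCBr | starting material
5 | [4-(trimethylsilyl)but-3-yn-1-yl]zinc bromide | C[Si](C)(C)C#CCC[Zn]Br | intermediate
6 | 2,4-dimethyl-3-[4-(trimethylsilyl)but-3-yn-1-yl]phenyl acetate | CC(=O)Oc1ccc(C)c(CCC#C[Si](C)(C)C)c1C | intermediate
7 | 3-(but-3-yn-1-yl)-2,4-dimethylphenol | C#CCCc1c(C)ccc(O)c1C | intermediate
8 | [3-(but-3-yn-1-yl)-2,4-dimethylphenoxy](tert-butyl)dimethylsilane | C#CCCc1c(C)ccc(O[Si](C)(C)C(C)(C)C)c1C | intermediate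
9 | (Z)-alkenylcopper, Cu on C9 cis to CH2SiMe3 | C[Si](C)(C)C/C(CCc1c(C)ccc(O[Si](C)(C)C(C)(C)C)c1C)=C\[Cu] | intermediate
10 | tert-butyl{3-[(3Z)-4-iodo-3-[(trimethylsilyl)methyl]but-3-en-1-yl]-2,4-dimethylphenoxy}dimethylsilane | C[Si](C)(C)C/C(CCc1c(C)ccc(O[Si](C)(C)C(C)(C)C)c1C)=C\I | intermediate
11 | 3-bromofuran | Brc1ccoc1 | starting material
12 | furan-3-yllithium | [Li]c1ccoc1 | intermediate
13 | 2-(furan-3-yl)ethan-1-ol | OCCc1ccoc1 | intermediate
14 | 3-(2-iodoethyl)furan | ICCc1ccoc1 | intermediate
15 | [2-(furan-3-yl)ethyl]zinc iodide | I[Zn]CCc1ccoc1 | intermediate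
16 | tert-butyl{3-[(3Z)-6-(furan-3-yl)-3-[(trimethylsilyl)methyl]hex-3-en-1-yl]-2,4-dimethylphenoxy}dimethylsilane | Cc1c(O[Si](C)(C)C(C)(C)C)ccc(C)c1CC/C(C[Si](C)(C)C)=C/CCc1ccoc1 | intermediate
17 | 3-[(3Z)-6-(furan-3-yl)-3-[(trimethylsilyl)methyl]hex-3-en-1-yl]-2,4-dimethylphenol (key-step precursor) | Cc1c(O)ccc(C)c1CC/C(C[Si](C)(C)C)=C/CCc1ccoc1 | intermediate
18 | acetoxy(aryloxy)-λ3-iodane from 17 and Ar*I(OAc)2 (lactamide stereochemistry not shown, here or for the free reagent) | CC(=O)OI(Oc1ccc(C)c(CC/C(C[Si](C)(C)C)=C/CCc2ccoc2)c1C)c1c(OC(C)C(=O)Nc2c(C)cc(C)cc2C)cccc1OC(C)C(=O)Nc1c(C)cc(C)cc1C | intermediate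
19 | (4aS,5R)-5-[2-(furan-3-yl)ethyl]-1,4a-dimethyl-6-methylidene-5,6,7,8-tetrahydronaphthalen-2(4aH)-one (9R,10S; key-step product) | C=C1CCC2=C(C)C(=O)C=C[C@@]2(C)[C@@H]1CCc1ccoc1 | intermediate
20 | copper dienolate of 21 (O3–Cu, C2=C3, C4=C5) | C=C1CCC2=C(C)C(O[Cu])=CC[C@@]2(C)[C@@H]1CCc1ccoc1 | intermediate
21 | (4aS,5R)-5-[2-(furan-3-yl)ethyl]-1,4a-dimethyl-6-methylidene-4,4a,5,6,7,8-hexahydronaphthalen-2(3H)-one | C=C1CCC2=C(C)C(=O)CC[C@@]2(C)[C@@H]1CCc1ccoc1 | intermediate
22 | lithium C3–C4 enolate, trans-fused (5S,9R,10S) | C=C1CC[C@H]2[C@@](C)(CCC(O[Li])=C2C)[C@@H]1CCc1ccoc1 | intermediate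
23 | (1S,4aS,5R,8aS)-5-[2-(furan-3-yl)ethyl]-1-(hydroxymethyl)-1,4a-dimethyl-6-methylideneoctahydronaphthalen-2(1H)-one (4S,5S,9R,10S) | C=C1CC[C@H]2[C@@](C)(CCC(=O)[C@]2(C)CO)[C@@H]1CCc1ccoc1 | intermediate
24 | C18 TBS ether of 23 | C=C1CC[C@H]2[C@@](C)(CCC(=O)[C@]2(C)CO[Si](C)(C)C(C)(C)C)[C@@H]1CCc1ccoc1 | intermediate
25 | potassium C2–C3 enolate of 24 | C=C1CC[C@H]2[C@@](C)(CC=C(O[K])[C@]2(C)CO[Si](C)(C)C(C)(C)C)[C@@H]1CCc1ccoc1 | intermediate
26 | (2S)-2-hydroxy-3-ketone, C18 TBS ether | C=C1CC[C@H]2[C@@](C)(C[C@H](O)C(=O)[C@]2(C)CO[Si](C)(C)C(C)(C)C)[C@@H]1CCc1ccoc1 | intermediate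
27 | (2S)-2-(triethylsilyloxy)-3-ketone, C18 TBS ether | C=C1CC[C@H]2[C@@](C)(C[C@H](O[Si](CC)(CC)CC)C(=O)[C@]2(C)CO[Si](C)(C)C(C)(C)C)[C@@H]1CCc1ccoc1 | intermediate
28 | (2S,3S)-3-alcohol, O2 TES, O18 TBS | C=C1CC[C@H]2[C@@](C)(C[C@H](O[Si](CC)(CC)CC)[C@@H](O)[C@]2(C)CO[Si](C)(C)C(C)(C)C)[C@@H]1CCc1ccoc1 | intermediate
29 | angelic acid, (Z)-2-methylbut-2-enoic acid | C/C=C(/C)C(=O)O | starting material
30 | angelic 2,4,6-trichlorobenzoic anhydride | C/C=C(/C)C(=O)OC(=O)c1c(Cl)cc(Cl)cc1Cl | intermediate
31 | 3-O-angelate, O2 TES, O18 TBS, furan intact | C=C1CC[C@H]2[C@@](C)(C[C@H](O[Si](CC)(CC)CC)[C@@H](OC(=O)/C(C)=C\C)[C@]2(C)CO[Si](C)(C)C(C)(C)C)[C@@H]1CCc1ccoc1 | intermediate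
32 | furan endoperoxide of 31 (2,3,7-trioxabicyclo[2.2.1]hept-5-ene; both bridgehead diastereomers) | C=C1CC[C@H]2[C@@](C)(C[C@H](O[Si](CC)(CC)CC)[C@@H](OC(=O)/C(C)=C\C)[C@]2(C)CO[Si](C)(C)C(C)(C)C)[C@@H]1CCC1=CC2OOC1O2 | intermediate
33 | (13Z)-15,16-dial | C=C1CC[C@H]2[C@@](C)(C[C@H](O[Si](CC)(CC)CC)[C@@H](OC(=O)/C(C)=C\C)[C@]2(C)CO[Si](C)(C)C(C)(C)C)[C@@H]1CC/C(=C/C=O)C=O | intermediate
34 | (13Z)-15,16-diol, O3 angelate, O2 TES, O18 TBS | C=C1CC[C@H]2[C@@](C)(C[C@H](O[Si](CC)(CC)CC)[C@@H](OC(=O)/C(C)=C\C)[C@]2(C)CO[Si](C)(C)C(C)(C)C)[C@@H]1CC/C(=C/CO)CO | intermediate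
35 | (2S,3S,4S,5S,9R,10S,13Z)-2,15,16,18-tetrahydroxylabda-8(17),13-dien-3-yl (Z)-2-methylbut-2-enoate, CNP0324138.1 | C=C1CC[C@H]2[C@@](C)(C[C@H](O)[C@@H](OC(=O)/C(C)=C\C)[C@]2(C)CO)[C@@H]1CC/C(=C/CO)CO | target

**Step count**

Total step count: 20. Longest linear sequence: 18 steps, from 1 through steps 1–6 and 9–20. Steps 7 and 8 form the side branch.

**Steps most likely to fail**

1. **Step 11.**
   - **Risks:**
     - The O–I bond may ionise before the C–C bond forms, which would erase the facial discrimination.
     - Closure at ortho C4 may compete.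
     - The fluoroalcohol may capture the cation.
     - Proton loss from C20 may lead to a quinone methide.
   - **Fallback (known chemistry):** starting from 17, the cyclisation is run without a chiral reagent, using PhI(OAc)2 in (CF3)2CHOH at 0 °C. This should give 19 together with its mirror image, the (4aR,5S)-dienone F1. The two are separated by preparative chromatography on a polysaccharide chiral stationary phase. The route is rejoined at 19.

2. **Step 13.**
   - **Risks:**
     - Proton transfer to the enolate may outrun the aldol addition.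
     - Formaldehyde may polymerise.
     - Enolate equilibration may allow a second hydroxymethylation at C2.
     - Facial selectivity at C4 may be incomplete.
   - **Fallback:** starting from 21, reduction and C–C bond formation are separated. The same Li/NH3 reduction is quenched with Me3SiCl/Et3N, and the regiodefined trimethylsilyl enol ether F2 is isolated. F2 then undergoes a Mukaiyama aldol reaction with aqueous formaldehyde under Yb(OTf)3 catalysis in THF at 25 °C. The route is rejoined at 23.

3. **Step 18.**
   - **Risks:**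
     - Acylation of O3, which is flanked by the quaternary C4 and the O2 silyl ether, may be slow.
     - The angeloyl unit may isomerise from Z to E on long heating.
     - Silicon may migrate from O2 to O3.
   - **Fallback:** the alkene is built on the ester and not brought in with the acid. Starting from 28, esterification with 2-[bis(2,2,2-trifluoroethoxy)phosphoryl]propanoic acid (EDC·HCl, DMAP, CH2Cl2) gives the phosphonopropionate ester F3. A Still–Gennari olefination with acetaldehyde (KN(SiMe3)2, 18-crown-6, THF, −78 °C) then forms the (Z)-2-methylbut-2-enoate. The route is rejoined at 31.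

Further compounds
F1 | step 11 | (4aR,5S)-5-[2-(furan-3-yl)ethyl]-1,4a-dimethyl-6-methylidene-5,6,7,8-tetrahydronaphthalen-2(4aH)-one (mirror image of 19) | C=C1CCC2=C(C)C(=O)C=C[C@]2(C)[C@H]1CCc1ccoc1
F2 | step 13 | trimethylsilyl C3–C4 enol ether, trans-fused (5S,9R,10S) | C=C1CC[C@H]2[C@@](C)(CCC(O[Si](C)(C)C)=C2C)[C@@H]1CCc1ccoc1
F3 | step 18 | 3-O-{2-[bis(2,2,2-trifluoroethoxy)phosphoryl]propanoyl} derivative of 28 (both epimers at the phosphonate α-carbon) | C=C1CC[C@H]2[C@@](C)(C[C@H](O[Si](CC)(CC)CC)[C@@H](OC(=O)C(C)P(=O)(OCC(F)(F)F)OCC(F)(F)F)[C@]2(C)CO[Si](C)(C)C(C)(C)C)[C@@H]1CCc1ccoc1
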